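All runs are simulated with constants of no real substance; scatter was added.

In a one-step world a product climbs to its plateau with a constant half-life, so each equal stretch of time adds the same fraction of what the stretch before it added. We hold the winter run, which is the very flask asked about, against that picture.

- winter: left-handed substrate 0.10 M; right-handed substrate 0.10 M; coupling partner 0.060 M (fed, over 15 min); free catalyst 0.69 mM; the very flask that is asked about, followed so far
- flask: left-handed substrate 0.10 M; coupling partner 0.0600 M (fed, over 15 min); free catalyst 0.69 mM; right-handed substrate 0.10 M; time 30 h

- winter (time / h: left-handed product / %, right-handed substrate / %): 1.00: 2.1, 49.6; 2.00: 4.5, 48.1; 3.00: 4.4, 48.6; 6.00: 6.1, 47.6; 12.0: 6.8, 47.4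

(each reading ± 0.5 percentage points)

- free catalyst is single-handed; left-handed substrate and right-handed substrate are mirror images of each other, charged as a racemate, each of them at the stated concentration
- reactions considered so far: coupling partner + catalyst intermediate B -> free catalyst + right-handed product; free catalyst + right-handed substrate <-> catalyst intermediate B; 2 coupling partner -> self-condensation product; coupling partner + catalyst intermediate A -> free catalyst + left-handed product; free catalyst + left-handed substrate <-> catalyst intermediate A
- the reaction counts as stopped when no species that holds the left-handed substrate and right-handed substrate together changes by six tenths of a point or more over the second half of the time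

- at 30 h, what has stopped the reaction, if anything has (no working catalyst is left / all of the left-handed substrate has reacted / the coupling partner has run out first / forward and back rates have come level / it is still moving)
- left-handed product at 30 h, in percent of the left-handed substrate and right-handed substrate together charged
- right-handed substrate at 30 h, in percent of the left-handed substrate and right-handed substrate together charged

In the winter run, left-handed product reaches 6.1% by 6.00 h and gains 0.7 percentage points in the next stretch of that length. The one-step picture turns this into a half-life of 1.92 h and a plateau of 6.89%.

The weak link is that late gain: it is the difference of two readings that each scatter by 0.5 points, so it is poorly known. We reforge it from the larger gains of the first two stretches of 3.00 h. These give 2.19 h as the gain half-life, the time in which what the product has still to gain falls by a factor of two, and a plateau of 7.17%. The time 30 h holds 13.7 such half-lives, so on this count the flask stands on its plateau.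

In the winter run at 12.0 h, right-handed substrate has fallen by 2.6 points against 6.8% of left-handed product, a ratio of 0.382, which puts it at 47.3%. None of the listed steps destroys catalyst, and each step that makes a product or the self-condensation product uses coupling partner, charged at 0.0600 M; we name the coupling partner as what ends this flask.

The forecast gives 7.1% and 47.3%, close to our figures, but for its ending it names no working catalyst is left, reading “a hidden first-order loss of catalyst”.

The flask gives 7.21% and 47.5%, and its ending is that the coupling partner has run out first: the coupling partner, the limiting reagent, stands at 0.17% of its charge, while the three catalyst forms still hold >99.9% of the catalyst charged.

    coupling partner + catalyst intermediate B → free catalyst + right-handed product (k = 62.0 L mol⁻¹ h⁻¹)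
    free catalyst + right-handed substrate ⇌ catalyst intermediate B (K = 260 L mol⁻¹, k = 30000 L mol⁻¹ h⁻¹)
    2 coupling partner → self-condensation product (k = 8.10 L mol⁻¹ h⁻¹)
    coupling partner + catalyst intermediate A → free catalyst + left-handed product (k = 1000 L mol⁻¹ h⁻¹)
    free catalyst + left-handed substrate ⇌ catalyst intermediate A (K = 57.0 L mol⁻¹, k = 45000 L mol⁻¹ h⁻¹)

The same flask read at 20 h, 9.13 gain half-lives in, stands at 7.08%, near the plateau counted. Between 15.0 h and 30.0 h the coupling partner in this flask halves on average every 4.59 h, longer than the gain half-life of 2.19 h. Left until 300 h, the flask gains 0.040 points more left-handed product, reaching 7.25%.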